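The benzene ring is made, not bought: arene carbons C10–C15, the C13 methyl and the C16–C18 side chain lie on one carbon chain continuing from C9, so the ring is disconnected at C10–C15 to an acyclic (E,Z,E)-triene. Heating tetraenoate 19 closes that bond by 6π electrocyclisation, and DDQ in the same flask aromatises the cyclohexadiene, giving the 1,2,4-trisubstituted arene with the C7–C9 stereotriad untouched. The precursor is assembled by Suzuki coupling of an E-vinylboronate (Roche ester, Evans syn aldol) with a Z-iodotrienoate (propargyl alcohol, vinylogous Horner–Wadsworth–Emmons). The 4-hydroxy-2-pyranone ring (O1, C2–C6) is annulated last.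

Key step: step 12

Assumption: atoms are numbered O1, C2–C6 (pyranone), C7–C9 (stereotriad), C10–C15 (benzene ring), C16–C18 (propenol); TBS = tert-butyldimethylsilyl, TBDPS = tert-butyldiphenylsilyl; the bis-TBS ethyl ester form of the tetraenoate is kept because the ester tolerates DDQ, and C18–OH is later capped as a TBDPS ether so that the primary TBS ether at C6 is the only silyl ether cleaved by buffered HF·pyridine.

Step 1
Reactants: 1 methyl (R)-3-hydroxy-2-methylpropanoate (Roche ester)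
Product: 2 methyl (2R)-3-[(tert-butyldimethylsilyl)oxy]-2-methylpropanoate
Conditions: TBSCl, imidazole, CH2Cl2, 0 °C → rt
Reagents that add atoms: tert-butyl(chloro)dimethylsilane (TBSCl), CC(C)(C)[Si](C)(C)Cl
Why: Imidazole-promoted silylation of a primary alcohol; the C7 stereocentre is not involved.

Step 2
Reactants: 2 methyl (2R)-3-[(tert-butyldimethylsilyl)oxy]-2-methylpropanoate
Product: 3 (2R)-3-[(tert-butyldimethylsilyl)oxy]-2-methylpropanal
Conditions: iBu2AlH (1.05 equiv), CH2Cl2, −78 °C; MeOH, aq. potassium sodium tartrate; used crude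
Reagents that add atoms: none
Why: Partial hydride reduction of an ester, in which the aluminium hemiacetal is stable at −78 °C and releases the aldehyde only on work-up; the aldehyde is used without chromatography to keep C7 intact.

Step 3
Reactants: 3 (2R)-3-[(tert-butyldimethylsilyl)oxy]-2-methylpropanal; 4 (R)-4-benzyl-3-propionyl-1,3-oxazolidin-2-one
Product: 7 (4R)-4-benzyl-3-[(2R,3S,4R)-5-(TBSO)-3-hydroxy-2,4-dimethylpentanoyl]-1,3-oxazolidin-2-one (all-syn C7/C8/C9 triad), via boron enolate 5 (not isolated), via boron aldolate 6 (not isolated)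
Conditions: 4, Bu2BOTf, Et3N, CH2Cl2, 0 °C; then 3, −78 → 0 °C; pH 7 buffer, MeOH, H2O2, 0 °C
Reagents that add atoms: none
Why: Evans syn aldol in which the Z-boron enolate reacts through a closed chair (Zimmerman–Traxler) transition state on the enolate face opposite the benzyl group, setting C8 and C9 syn under auxiliary control and, with the (R)-aldehyde, syn to the C7 methyl as well.

Step 4
Reactants: 7 (4R)-4-benzyl-3-[(2R,3S,4R)-5-(TBSO)-3-hydroxy-2,4-dimethylpentanoyl]-1,3-oxazolidin-2-one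
Product: 8 (4R)-4-benzyl-3-[(2R,3S,4R)-3,5-bis(TBSO)-2,4-dimethylpentanoyl]-1,3-oxazolidin-2-one
Conditions: TBSOTf, 2,6-lutidine, CH2Cl2, −78 → 0 °C
Reagents that add atoms: tert-butyldimethylsilyl triflate (TBSOTf), CC(C)(C)[Si](C)(C)OS(=O)(=O)C(F)(F)F
Why: Silyl triflate silylation of a hindered secondary alcohol, which also blocks retro-aldol cleavage in the following steps.

Step 5
Reactants: 8 (4R)-4-benzyl-3-[(2R,3S,4R)-3,5-bis(TBSO)-2,4-dimethylpentanoyl]-1,3-oxazolidin-2-one
Product: 9 (2S,3R,4R)-3,5-bis(TBSO)-2,4-dimethylpentan-1-ol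
Conditions: LiBH4, MeOH (2 equiv), THF, 0 °C → rt
Reagents that add atoms: none
Why: Reductive cleavage of the N-acyl oxazolidinone by borohydride at the exocyclic carbonyl, which frees C10 as the primary alcohol without touching C9 and returns the auxiliary.

Step 6
Reactants: 9 (2S,3R,4R)-3,5-bis(TBSO)-2,4-dimethylpentan-1-ol
Product: 10 (2R,3S,4R)-3,5-bis(TBSO)-2,4-dimethylpentanal
Conditions: Dess–Martin periodinane, CH2Cl2, 0 °C → rt; used crude
Reagents that add atoms: none
Why: Dess–Martin oxidation is neutral enough to give the α-branched aldehyde without epimerising C9.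

Step 7
Reactants: 10 (2R,3S,4R)-3,5-bis(TBSO)-2,4-dimethylpentanal
Product: 11 2-[(1E,3S,4R,5R)-4,6-bis(TBSO)-3,5-dimethylhex-1-en-1-yl]-4,4,5,5-tetramethyl-1,3,2-dioxaborolane
Conditions: Cl2CHBpin, CrCl2 (8 equiv), LiI, THF, rt
Reagents that add atoms: 2-(dichloromethyl)-4,4,5,5-tetramethyl-1,3,2-dioxaborolane (Cl2CHBpin), ClC(Cl)B1OC(C)(C)C(C)(C)O1
Why: Takai-type olefination with a boryl-substituted geminal dichromium reagent, whose addition and anti elimination place boron trans to the chain (E at C10=C11) under non-basic conditions that leave C9 untouched.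

Step 8
Reactants: 12 propargyl alcohol
Product: 14 (2Z)-3-iodo-2-methylprop-2-en-1-ol, via magnesium chelate 13 (not isolated)
Conditions: MeMgBr (2.5 equiv), CuI (10 mol %), THF, −20 °C → rt; then I2, −78 °C → rt
Reagents that add atoms: methylmagnesium bromide, C[Mg]Br; iodine, II
Why: Copper-catalysed, alkoxide-directed anti-carbomagnesiation delivers the methyl group to C13 and forms a five-membered vinylmagnesium chelate, so that iodinolysis with retention puts iodine cis to the CH2OH group (Z at C12=C13).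

Step 9
Reactants: 14 (2Z)-3-iodo-2-methylprop-2-en-1-ol
Product: 15 (2Z)-3-iodo-2-methylprop-2-enal
Conditions: activated MnO2, CH2Cl2, rt, dark; filtered and used at once
Reagents that add atoms: none
Why: Heterogeneous allylic oxidation with MnO2 is neutral and fast, which limits Z to E isomerisation of the β-iodoenal.

Step 10
Reactants: 15 (2Z)-3-iodo-2-methylprop-2-enal; 16 triethyl 4-phosphonocrotonate
Product: 18 ethyl (2E,4E,6Z)-7-iodo-6-methylhepta-2,4,6-trienoate, via lithiated phosphonate 17 (not isolated)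
Conditions: 16, LiN(SiMe3)2, THF, −78 °C; then 15, −78 → 0 °C, dark
Reagents that add atoms: none
Why: Vinylogous Horner–Wadsworth–Emmons olefination, in which the stabilised allyl phosphonate anion reacts at its α-carbon and reversible addition favours the E alkene at C14=C15 while the C16=C17 alkene stays E.

Step 11
Reactants: 11 2-[(1E,3S,4R,5R)-4,6-bis(TBSO)-3,5-dimethylhex-1-en-1-yl]-4,4,5,5-tetramethyl-1,3,2-dioxaborolane; 18 ethyl (2E,4E,6Z)-7-iodo-6-methylhepta-2,4,6-trienoate
Product: 19 ethyl (2E,4E,6Z,8E,10S,11R,12R)-11,13-bis(TBSO)-6,10,12-trimethyltrideca-2,4,6,8-tetraenoate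
Conditions: Pd(dppf)Cl2·CH2Cl2 (5 mol %), K3PO4 (aq.), THF, rt, dark, degassed
Reagents that add atoms: none
Why: Suzuki–Miyaura coupling forms C11–C12 with retention of both alkene geometries (oxidative addition of zerovalent palladium to the Z-iodide, transmetallation of the E-boronate), and room temperature keeps the triene from closing early.

Step 12
Reactants: 19 ethyl (2E,4E,6Z,8E,10S,11R,12R)-11,13-bis(TBSO)-6,10,12-trimethyltrideca-2,4,6,8-tetraenoate
Product: 21 ethyl (2E)-3-{2-[(2S,3R,4R)-3,5-bis(TBSO)-4-methylpentan-2-yl]-5-methylphenyl}prop-2-enoate, via cis-cyclohexadiene 20 (not isolated)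
Conditions: toluene (dilute, degassed), 110 °C, sealed tube; cool to rt; DDQ (1.2 equiv), rt
Reagents that add atoms: none
Why: On heating, the (E,Z,E)-triene spanning C10–C15 folds into its s-cis,s-cis conformer and undergoes a thermal six-electron electrocyclisation in the disrotatory mode, which forms the C10–C15 σ-bond and closes the six-membered carbocycle as cis-5,6-disubstituted cyclohexa-1,3-diene 20; DDQ then takes hydride from C10 or C15 and the cyclohexadienyl cation loses a proton to give the benzene ring. The closest known reaction type is the thermal hexatriene-to-cyclohexadiene electrocyclisation followed by quinone dehydrogenation. The two transient sp3 centres at C10 and C15 are erased on aromatisation, so no stereocontrol is needed, and the C7–C9 stereotriad lies outside the reacting π-system. The selectivity required is periselectivity: only the C10–C15 triene has a Z central alkene (C12=C13), while the E alkene at C14=C15 rules out both the C12–C17 six-electron closure and any eight-electron closure. The C13 methyl is trans to C11 and C10=C11 is E, so 1,5- and 1,7-hydrogen shifts should not compete, and the 1,2,4-substitution pattern follows from the order of the chain carbons.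

Step 13
Reactants: 21 ethyl (2E)-3-{2-[(2S,3R,4R)-3,5-bis(TBSO)-4-methylpentan-2-yl]-5-methylphenyl}prop-2-enoate
Product: 22 (2E)-3-{2-[(2S,3R,4R)-3,5-bis(TBSO)-4-methylpentan-2-yl]-5-methylphenyl}prop-2-en-1-ol
Conditions: iBu2AlH (2.5 equiv), CH2Cl2, −78 °C; aq. potassium sodium tartrate
Reagents that add atoms: none
Why: 1,2-Reduction of the conjugated ester by the aluminium hydride gives the E allylic alcohol without touching the silyl ethers.

Step 14
Reactants: 22 (2E)-3-{2-[(2S,3R,4R)-3,5-bis(TBSO)-4-methylpentan-2-yl]-5-methylphenyl}prop-2-en-1-ol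
Product: 23 tert-butyldiphenylsilyl ether of 22 (C18–OTBDPS; C6–OTBS and C8–OTBS unchanged)
Conditions: TBDPSCl, imidazole, CH2Cl2, 0 °C → rt
Reagents that add atoms: tert-butyl(chloro)diphenylsilane (TBDPSCl), CC(C)(C)[Si](Cl)(c1ccccc1)c1ccccc1
Why: Imidazole-promoted silylation of the primary allylic alcohol with a group that is far more acid-stable than the primary TBS ether yet falls to fluoride at the end.

Step 15
Reactants: 23 tert-butyldiphenylsilyl ether of 22
Product: 24 (2R,3R,4S)-3-(TBSO)-4-{2-[(1E)-3-(TBDPSO)prop-1-en-1-yl]-4-methylphenyl}-2-methylpentan-1-ol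
Conditions: HF·pyridine, pyridine, THF, 0 °C → rt
Reagents that add atoms: none
Why: Kinetically selective fluoride-mediated desilylation removes the unhindered primary TBS ether, while the secondary TBS ether flanked by two branched carbons and the TBDPS ether survive.

Step 16
Reactants: 24 (2R,3R,4S)-3-(TBSO)-4-{2-[(1E)-3-(TBDPSO)prop-1-en-1-yl]-4-methylphenyl}-2-methylpentan-1-ol
Product: 25 (2S,3R,4S)-3-(TBSO)-4-{2-[(1E)-3-(TBDPSO)prop-1-en-1-yl]-4-methylphenyl}-2-methylpentanal
Conditions: Dess–Martin periodinane, CH2Cl2, 0 °C → rt; used crude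
Reagents that add atoms: none
Why: Dess–Martin oxidation gives the C6 aldehyde under neutral conditions that spare the C7 stereocentre and the allylic silyl ether.

Step 17
Reactants: 25 (2S,3R,4S)-3-(TBSO)-4-{2-[(1E)-3-(TBDPSO)prop-1-en-1-yl]-4-methylphenyl}-2-methylpentanal; 26 ethyl 2-ethylacetoacetate
Product: 28 ethyl (6R,7R,8S)-7-(TBSO)-2-ethyl-5-hydroxy-6-methyl-3-oxo-8-{2-[(1E)-3-(TBDPSO)prop-1-en-1-yl]-4-methylphenyl}nonanoate (epimers at C2 and C5 of the ester chain), via dilithium dianion 27 (not isolated)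
Conditions: 26 (3 equiv), LiN(iPr)2 (6.2 equiv), THF, −78 → 0 °C; then 25, −78 °C; aq. NH4Cl
Reagents that add atoms: none
Why: Aldol addition of a β-ketoester dianion, whose terminal carbanion adds 1,2 to the aldehyde at −78 °C faster than it can deprotonate C7; the new carbinol centre is of no consequence because it is oxidised in the next step.

Step 18
Reactants: 28 ethyl (6R,7R,8S)-7-(TBSO)-2-ethyl-5-hydroxy-6-methyl-3-oxo-8-arylnonanoate
Product: 29 ethyl (6S,7R,8S)-7-(TBSO)-2-ethyl-6-methyl-3,5-dioxo-8-{2-[(1E)-3-(TBDPSO)prop-1-en-1-yl]-4-methylphenyl}nonanoate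
Conditions: Dess–Martin periodinane, CH2Cl2, 0 °C → rt
Reagents that add atoms: none
Why: Dess–Martin oxidation of the secondary alcohol gives the 3,5-diketoester, which exists largely as its enol and so protects C7 from epimerisation.

Step 19
Reactants: 29 ethyl (6S,7R,8S)-7-(TBSO)-2-ethyl-6-methyl-3,5-dioxo-8-arylnonanoate
Product: 30 6-[(2S,3R,4S)-3-(TBSO)-4-{2-[(1E)-3-(TBDPSO)prop-1-en-1-yl]-4-methylphenyl}pentan-2-yl]-3-ethyl-4-hydroxy-2H-pyran-2-one
Conditions: DBU, toluene, rt → 60 °C; aq. NaH2PO4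
Reagents that add atoms: none
Why: Base-mediated lactonisation, in which the enolate oxygen at C6 attacks the ethyl ester, ethoxide leaves and tautomerisation gives the 4-hydroxy-2-pyranone; the diketone stays as its central enolate, so C7 is not deprotonated and the C8 silyl ether is not eliminated.

Step 20
Reactants: 30 6-[(2S,3R,4S)-3-(TBSO)-4-{2-[(1E)-3-(TBDPSO)prop-1-en-1-yl]-4-methylphenyl}pentan-2-yl]-3-ethyl-4-hydroxy-2H-pyran-2-one
Product: 31 veramycin A, 3-ethyl-4-hydroxy-6-[(2S,3R,4S)-3-hydroxy-4-{2-[(1E)-3-hydroxyprop-1-en-1-yl]-4-methylphenyl}pentan-2-yl]-2H-pyran-2-one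
Conditions: TBAF (6 equiv), THF, rt → 45 °C; aq. NH4Cl
Reagents that add atoms: none
Why: Fluoride-mediated global desilylation removes the TBDPS ether at C18 and the hindered TBS ether at C8, while the pyranone is held as its stable anion until work-up.

Compound list
1 | methyl (R)-3-hydroxy-2-methylpropanoate (Roche ester) | OC[C@@H](C)C(=O)OC | starting material
2 | methyl (2R)-3-[(tert-butyldimethylsilyl)oxy]-2-methylpropanoate | CC(C)(C)[Si](C)(C)OC[C@@H](C)C(=O)OC | intermediate
3 | (2R)-3-[(tert-butyldimethylsilyl)oxy]-2-methylpropanal | CC(C)(C)[Si](C)(C)OC[C@@H](C)C=O | intermediate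
4 | (R)-4-benzyl-3-propionyl-1,3-oxazolidin-2-one | CCC(=O)N1[C@H](Cc2ccccc2)COC1=O | starting material
5 | (Z)-dibutylboron enolate of 4 (methyl cis to O–B) | C/C=C(\OB(CCCC)CCCC)N1[C@H](Cc2ccccc2)COC1=O | intermediate (not isolated)
6 | dibutylboron aldolate of 7 (C8–O–BBu2) | CC(C)(C)[Si](C)(C)OC[C@@H](C)[C@H](OB(CCCC)CCCC)[C@@H](C)C(=O)N1[C@H](Cc2ccccc2)COC1=O | intermediate (not isolated)
7 | (4R)-4-benzyl-3-[(2R,3S,4R)-5-(TBSO)-3-hydroxy-2,4-dimethylpentanoyl]-1,3-oxazolidin-2-one | CC(C)(C)[Si](C)(C)OC[C@@H](C)[C@H](O)[C@@H](C)C(=O)N1[C@H](Cc2ccccc2)COC1=O | intermediate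
8 | (4R)-4-benzyl-3-[(2R,3S,4R)-3,5-bis(TBSO)-2,4-dimethylpentanoyl]-1,3-oxazolidin-2-one | CC(C)(C)[Si](C)(C)OC[C@@H](C)[C@H](O[Si](C)(C)C(C)(C)C)[C@@H](C)C(=O)N1[C@H](Cc2ccccc2)COC1=O | intermediate
9 | (2S,3R,4R)-3,5-bis(TBSO)-2,4-dimethylpentan-1-ol | CC(C)(C)[Si](C)(C)OC[C@@H](C)[C@H](O[Si](C)(C)C(C)(C)C)[C@@H](C)CO | intermediate
10 | (2R,3S,4R)-3,5-bis(TBSO)-2,4-dimethylpentanal | CC(C)(C)[Si](C)(C)OC[C@@H](C)[C@H](O[Si](C)(C)C(C)(C)C)[C@@H](C)C=O | intermediate
11 | 2-[(1E,3S,4R,5R)-4,6-bis(TBSO)-3,5-dimethylhex-1-en-1-yl]-4,4,5,5-tetramethyl-1,3,2-dioxaborolane | CC(C)(C)[Si](C)(C)OC[C@@H](C)[C@H](O[Si](C)(C)C(C)(C)C)[C@@H](C)/C=C/B1OC(C)(C)C(C)(C)O1 | intermediate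
12 | propargyl alcohol | C#CCO | starting material
13 | 4-methyl-2,5-dihydro-1,2-oxamagnesole (cyclic vinylmagnesium alkoxide) | CC1=C[Mg]OC1 | intermediate (not isolated)
14 | (2Z)-3-iodo-2-methylprop-2-en-1-ol | OC/C(C)=C\I | intermediate
15 | (2Z)-3-iodo-2-methylprop-2-enal | O=C/C(C)=C\I | intermediate
16 | triethyl 4-phosphonocrotonate | CCOC(=O)/C=C/CP(=O)(OCC)OCC | starting material
17 | lithium salt of 16 (phosphonate-stabilised allyl anion) | [Li+].CCOC(=O)/C=C/[CH-]P(=O)(OCC)OCC | intermediate (not isolated)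
18 | ethyl (2E,4E,6Z)-7-iodo-6-methylhepta-2,4,6-trienoate | CCOC(=O)/C=C/C=C/C(C)=C\I | intermediate
19 | ethyl (2E,4E,6Z,8E,10S,11R,12R)-11,13-bis(TBSO)-6,10,12-trimethyltrideca-2,4,6,8-tetraenoate | CC(C)(C)[Si](C)(C)OC[C@@H](C)[C@H](O[Si](C)(C)C(C)(C)C)[C@@H](C)/C=C/C=C(C)\C=C\C=C\C(=O)OCC | intermediate (key-step precursor)
20 | ethyl (2E)-3-{cis-6-[(2S,3R,4R)-3,5-bis(TBSO)-4-methylpentan-2-yl]-3-methylcyclohexa-2,4-dien-1-yl}prop-2-enoate (both cis diastereomers expected; one drawn) | CC(C)(C)[Si](C)(C)OC[C@@H](C)[C@H](O[Si](C)(C)C(C)(C)C)[C@@H](C)[C@@H]1C=CC(C)=C[C@@H]1/C=C/C(=O)OCC | intermediate (not isolated)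
21 | ethyl (2E)-3-{2-[(2S,3R,4R)-3,5-bis(TBSO)-4-methylpentan-2-yl]-5-methylphenyl}prop-2-enoate | CC(C)(C)[Si](C)(C)OC[C@@H](C)[C@H](O[Si](C)(C)C(C)(C)C)[C@@H](C)c1ccc(C)cc1/C=C/C(=O)OCC | intermediate (key-step product)
22 | (2E)-3-{2-[(2S,3R,4R)-3,5-bis(TBSO)-4-methylpentan-2-yl]-5-methylphenyl}prop-2-en-1-ol | CC(C)(C)[Si](C)(C)OC[C@@H](C)[C@H](O[Si](C)(C)C(C)(C)C)[C@@H](C)c1ccc(C)cc1/C=C/CO | intermediate
23 | tert-butyldiphenylsilyl ether of 22 | CC(C)(C)[Si](C)(C)OC[C@@H](C)[C@H](O[Si](C)(C)C(C)(C)C)[C@@H](C)c1ccc(C)cc1/C=C/CO[Si](c2ccccc2)(c3ccccc3)C(C)(C)C | intermediate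
24 | (2R,3R,4S)-3-(TBSO)-4-{2-[(1E)-3-(TBDPSO)prop-1-en-1-yl]-4-methylphenyl}-2-methylpentan-1-ol | OC[C@@H](C)[C@H](O[Si](C)(C)C(C)(C)C)[C@@H](C)c1ccc(C)cc1/C=C/CO[Si](c2ccccc2)(c3ccccc3)C(C)(C)C | intermediate
25 | (2S,3R,4S)-3-(TBSO)-4-{2-[(1E)-3-(TBDPSO)prop-1-en-1-yl]-4-methylphenyl}-2-methylpentanal | O=C[C@@H](C)[C@H](O[Si](C)(C)C(C)(C)C)[C@@H](C)c1ccc(C)cc1/C=C/CO[Si](c2ccccc2)(c3ccccc3)C(C)(C)C | intermediate
26 | ethyl 2-ethylacetoacetate | CCOC(=O)C(CC)C(C)=O | starting material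
27 | dilithium dianion of 26 | [Li+].[Li+].CCOC(=O)[C-](CC)C(=O)[CH2-] | intermediate (not isolated)
28 | ethyl (6R,7R,8S)-7-(TBSO)-2-ethyl-5-hydroxy-6-methyl-3-oxo-8-{2-[(1E)-3-(TBDPSO)prop-1-en-1-yl]-4-methylphenyl}nonanoate (epimers at C2 and C5) | CCOC(=O)C(CC)C(=O)CC(O)[C@@H](C)[C@H](O[Si](C)(C)C(C)(C)C)[C@@H](C)c1ccc(C)cc1/C=C/CO[Si](c2ccccc2)(c3ccccc3)C(C)(C)C | intermediate
29 | ethyl (6S,7R,8S)-7-(TBSO)-2-ethyl-6-methyl-3,5-dioxo-8-{2-[(1E)-3-(TBDPSO)prop-1-en-1-yl]-4-methylphenyl}nonanoate | CCOC(=O)C(CC)C(=O)CC(=O)[C@@H](C)[C@H](O[Si](C)(C)C(C)(C)C)[C@@H](C)c1ccc(C)cc1/C=C/CO[Si](c2ccccc2)(c3ccccc3)C(C)(C)C | intermediate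
30 | 6-[(2S,3R,4S)-3-(TBSO)-4-{2-[(1E)-3-(TBDPSO)prop-1-en-1-yl]-4-methylphenyl}pentan-2-yl]-3-ethyl-4-hydroxy-2H-pyran-2-one | CCc1c(O)cc([C@@H](C)[C@H](O[Si](C)(C)C(C)(C)C)[C@@H](C)c2ccc(C)cc2/C=C/CO[Si](c3ccccc3)(c4ccccc4)C(C)(C)C)oc1=O | intermediate
31 | veramycin A | CCc1c(O)cc([C@@H](C)[C@H](O)[C@@H](C)c2ccc(C)cc2/C=C/CO)oc1=O | target

Total step count: 20. Longest linear sequence: 17 steps (steps 1–7 and 11–20).

Steps most likely to fail

Step 12 (ring closure and dehydrogenation). On heating, the tetraenoate may scramble its alkene geometry, which would open eight-electron pathways, or oligomerise through Diels–Alder reaction of its dienoate terminus, before the C10–C15 triene closes. Fallback: close the ring on a shorter trienal and attach C17–C18 afterwards. Setting out from 15, Wittig reaction with (triphenylphosphoranylidene)acetaldehyde (toluene, rt) should give (2E,4Z)-5-iodo-4-methylpenta-2,4-dienal F1. Suzuki coupling of this with 11 (Pd(dppf)Cl2·CH2Cl2, K3PO4, THF/H2O, rt) should give (2E,4Z,6E,8S,9R,10R)-9,11-bis(TBSO)-4,8,10-trimethylundeca-2,4,6-trienal F2, which has no fourth alkene and therefore no eight-electron manifold. Heating in toluene and then DDQ should give 2-[(2S,3R,4R)-3,5-bis(TBSO)-4-methylpentan-2-yl]-5-methylbenzaldehyde F3. Horner–Wadsworth–Emmons olefination with triethyl phosphonoacetate (NaH, THF, 0 °C) comes back to the route at 21.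

Step 10 (vinylogous olefination of the β-iodoenal). The Z geometry at C12=C13 may be lost by reversible addition–elimination at the iodine-bearing carbon under basic conditions, and the new C14=C15 alkene may form with incomplete E selectivity. Fallback: couple first and extend the chain afterwards. Setting out from 14, Suzuki coupling with 11 (same catalyst, rt), while the iodide is still a configurationally stable allylic alcohol, should give (2Z,4E,6S,7R,8R)-7,9-bis(TBSO)-2,6,8-trimethylnona-2,4-dien-1-ol F4. MnO2 oxidation should give (2Z,4E,6S,7R,8R)-7,9-bis(TBSO)-2,6,8-trimethylnona-2,4-dienal F5. The vinylogous Horner–Wadsworth–Emmons reaction with 16 (LiN(SiMe3)2, THF, −78 → 0 °C) then comes back to the route at 19, bypassing 15 and 18.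

Step 11 (Suzuki coupling). The α-branched vinylboronate may protodeboronate, and the aqueous base may isomerise or hydrolyse the iodotrienoate before transmetallation occurs. Fallback: a base-free Stille coupling. Setting out from 10, Takai-type olefination with Bu3SnCHBr2, CrCl2 and LiI (THF/DMF, rt) should give tributyl[(1E,3S,4R,5R)-4,6-bis(TBSO)-3,5-dimethylhex-1-en-1-yl]stannane F6. Stille coupling with 18 (Pd(PPh3)4, CuI, CsF, DMF, rt, dark) comes back to the route at 19.

Further compounds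
F1 | step 12 | (2E,4Z)-5-iodo-4-methylpenta-2,4-dienal | O=C/C=C/C(C)=C\I
F2 | step 12 | (2E,4Z,6E,8S,9R,10R)-9,11-bis(TBSO)-4,8,10-trimethylundeca-2,4,6-trienal | CC(C)(C)[Si](C)(C)OC[C@@H](C)[C@H](O[Si](C)(C)C(C)(C)C)[C@@H](C)/C=C/C=C(C)\C=C\C=O
F3 | step 12 | 2-[(2S,3R,4R)-3,5-bis(TBSO)-4-methylpentan-2-yl]-5-methylbenzaldehyde | CC(C)(C)[Si](C)(C)OC[C@@H](C)[C@H](O[Si](C)(C)C(C)(C)C)[C@@H](C)c1ccc(C)cc1C=O
F4 | step 10 | (2Z,4E,6S,7R,8R)-7,9-bis(TBSO)-2,6,8-trimethylnona-2,4-dien-1-ol | CC(C)(C)[Si](C)(C)OC[C@@H](C)[C@H](O[Si](C)(C)C(C)(C)C)[C@@H](C)/C=C/C=C(C)\CO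
F5 | step 10 | (2Z,4E,6S,7R,8R)-7,9-bis(TBSO)-2,6,8-trimethylnona-2,4-dienal | CC(C)(C)[Si](C)(C)OC[C@@H](C)[C@H](O[Si](C)(C)C(C)(C)C)[C@@H](C)/C=C/C=C(C)\C=O
F6 | step 11 | tributyl[(1E,3S,4R,5R)-4,6-bis(TBSO)-3,5-dimethylhex-1-en-1-yl]stannane | CC(C)(C)[Si](C)(C)OC[C@@H](C)[C@H](O[Si](C)(C)C(C)(C)C)[C@@H](C)/C=C/[Sn](CCCC)(CCCC)CCCC
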